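You asked for a quick number on these flasks, and I started from the constants below.

    partner + free catalyst + left-handed substrate → free catalyst + left-handed product (k1 = 163 M⁻² min⁻¹, Ea1 = 40.0 kJ mol⁻¹)
    partner + free catalyst + right-handed substrate → free catalyst + right-handed product (k2 = 85.6 M⁻² min⁻¹, Ea2 = 50.0 kJ mol⁻¹)
    left-handed substrate + racemization catalyst ⇌ right-handed substrate + racemization catalyst, rate k3*[racemization catalyst]*[left-handed substrate] forward; the back reaction follows from the equilibrium constant (k3 = 421 M⁻¹ min⁻¹, Ea3 = 43.0 kJ mol⁻¹)
    (constants at 25 °C)

| setting | larch | oak | birch | ash |
|---|---|---|---|---|
| left-handed substrate | 0.052 M | 0.052 M | 0.052 M | 0.052 M |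
| partner | 2.50 equiv | 2.50 equiv | 2.50 equiv | 2.50 equiv |
| free catalyst | 11 mol% | 11 mol% | 11 mol% | 11 mol% |
| racemization catalyst | 2.7 mol% | 2.7 mol% | 2.7 mol% | 2.7 mol% |
| right-handed substrate | 0.052 M | 0.052 M | 0.052 M | 0.052 M |
| temperature | 45 °C | 5 °C | −15 °C | 25 °C |
| time | 40 min | 40 min | 40 min | 40 min |

- free catalyst is single-handed; left-handed substrate and right-handed substrate are mirror images of each other, charged as a racemate, each of them at the stated concentration
- the constants hold at 25 °C; other temperatures follow from the activation energies
- an excess is the difference of the two amounts in percent of their sum
- an excess is below zero if the other one leads

1. the flask with the highest excess of left-handed product over right-handed product ("all alike" if they lie within 1.5 percentage points) (larch / oak / birch / ash / all alike)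
2. excess of left-handed product over right-handed product at the end, larch
3. excess of left-handed product over right-handed product at the end, oak
4. excess of left-handed product over right-handed product at the end, birch
5. excess of left-handed product over right-handed product at the end, ash

Your hunch was that larch would lead, since racemization speeds up by a factor of 44 from birch to larch. I reckoned otherwise: from birch to larch the step to right-handed product gains more than the step to left-handed product, by a factor of 81 against 34.

Both steps use the same partner and free catalyst. So while the two substrates stood equal, the products formed in the ratio s of the two constants at the flask's temperature, and I took the plain excess as (s − 1)/(s + 1):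

larch: s = 1.48, plain excess 19.3%

oak: s = 2.54, plain excess 43.6%

birch: s = 3.56, plain excess 56.1%

ash: s = 1.90, plain excess 31.1%

This ratio, the selectivity factor, was what I carried forward. Racemization I treated as the correction. Left-handed substrate is consumed faster and racemization refills it, so I let the substrates part by a steady fraction x of their sum:

x = (difference of the two constants) × free catalyst × partner / (4 × racemization constant × racemization catalyst)

For birch, with the partner as charged, x came to 4.45%, which lowers the excess by x times (1 − the square of the plain excess), or 3 percentage points. Birch then still stood at 53.1%, more than the plain 43.6% of oak, so I committed to birch.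

The forecast gave 18.4% for larch, 41.7% for oak, 54.2% for birch and 29.8% for ash, and named birch: “Racemization is too slow to give dynamic resolution”.

The simulation gave 18.5% for larch, 41.7% for oak, 54.2% for birch and 29.8% for ash, with birch highest. Birch ended 1.9 points under its plain excess and larch 0.80 points under its own. The neighbour of larch, kept at 60 °C with all amounts and the time held, took the same reckoning: from the 1.48 of larch, s fell to 1.25, a plain excess of 11.0%. That neighbour gave 10.5%, with right-handed product at 44.7% of the substrates charged.

The constants used here were chosen freely; the result is computed.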